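**Strategy.** Everything rests on cutting the 1,4-dioxane ring at its aryl ether bond O1–C8a. Since C8a is an sp2 carbon of ring A (the allyl- and methoxy-substituted benzene ring), this bond can be made last by intramolecular palladium-catalysed C–O coupling without touching the C2 (aryl) or C3 (methyl) stereocentres. One operation closes the heterocycle and converts a threo open-chain alcohol into the trans-2,3-disubstituted benzodioxane. The cyclisation substrate is a (1R,2R)-1-aryl-2-aryloxypropan-1-ol with bromine ortho to the ether oxygen and the syringyl phenol masked as a TIPS ether; its two centres come from a chiral-pool Mitsunobu inversion and a Felkin–Anh ketone reduction.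

Key step: step 7

Remark on the chemistry: the target is the trans-(2R,3R) isomer, and the threo-(1R,2R) alcohol maps onto it with unchanged descriptors because ring closure and desilylation alter no bond or CIP ranking at either centre. An α-aryloxy aldehyde is avoided on the way to the cyclisation substrate (it epimerises easily and its aryl ether oxygen chelates weakly), and a Weinreb amide, ketone and Felkin–Anh reduction sequence is used instead.

**Route**

Step 1
Reactants: 1 eugenol (4-allyl-2-methoxyphenol)
Product: 2 4-allyl-2-bromo-6-methoxyphenol
Conditions: NBS (1.0 equiv), i-Pr2NH (10 mol %), CH2Cl2, 0 °C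
Reagents that add atoms: N-bromosuccinimide, O=C1CCC(=O)N1Br
Why: Amine-catalysed electrophilic aromatic bromination should hit the only open position ortho to the hydroxyl, since the para position carries the allyl group and the other ortho position the methoxy group, and the activated phenol ring should react much faster than the isolated terminal alkene.

Step 2
Reactants: 2 4-allyl-2-bromo-6-methoxyphenol; 3 methyl (S)-lactate
Product: 4 methyl (2R)-2-(4-allyl-2-bromo-6-methoxyphenoxy)propanoate
Conditions: PPh3, DIAD, THF, 0 °C to rt
Reagents that add atoms: none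
Why: In this Mitsunobu etherification the acidic phenol should displace the phosphonium-activated lactate hydroxyl by SN2 with inversion, so the (S)-carbinol becomes the (R)-aryl ether that ends up as C3 of the target.

Step 3
Reactants: 4 methyl (2R)-2-(4-allyl-2-bromo-6-methoxyphenoxy)propanoate
Product: 5 (2R)-2-(4-allyl-2-bromo-6-methoxyphenoxy)-N-methoxy-N-methylpropanamide
Conditions: MeNH(OMe)·HCl, i-PrMgCl, THF, −20 to −10 °C; aq. NH4Cl
Reagents that add atoms: N,O-dimethylhydroxylamine hydrochloride, CNOC.Cl
Why: Weinreb amide formation by aminolysis of the ester with the chloromagnesium amide made in situ should be fast at low temperature, where the α-aryloxy stereocentre is not enolised and the Grignard base is consumed by the amine salt before it can touch the aryl bromide.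

Step 4
Reactants: 6 4-bromo-2,6-dimethoxyphenol
Product: 7 (4-bromo-2,6-dimethoxyphenoxy)triisopropylsilane
Conditions: TIPSCl, imidazole, DMF, rt
Reagents that add atoms: triisopropylsilyl chloride, CC(C)[Si](Cl)(C(C)C)C(C)C
Why: Imidazole-promoted silylation of the phenol is routine for 2,6-dimethoxyphenols, and the TIPS ether, shielded by both methoxy groups, should survive the Grignard, hydride and carbonate steps yet fall to fluoride.

Step 5
Reactants: 7 (4-bromo-2,6-dimethoxyphenoxy)triisopropylsilane; 5 (2R)-2-(4-allyl-2-bromo-6-methoxyphenoxy)-N-methoxy-N-methylpropanamide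
Product: 9 (2R)-2-(4-allyl-2-bromo-6-methoxyphenoxy)-1-[3,5-dimethoxy-4-(triisopropylsilyloxy)phenyl]propan-1-one, via aryl Grignard reagent 8 (not isolated)
Conditions: Mg turnings (I2 activation), THF, 45 °C; then 5, THF, 0 °C; aq. NH4Cl
Reagents that add atoms: none
Why: In this Weinreb ketone synthesis the aryl Grignard reagent from magnesium insertion should add only once, because the chelated tetrahedral adduct collapses to the ketone only on aqueous quench, and an aryl Grignard reagent should not exchange with the aryl bromide of 5 at 0 °C.

Step 6
Reactants: 9 (2R)-2-(4-allyl-2-bromo-6-methoxyphenoxy)-1-[3,5-dimethoxy-4-(triisopropylsilyloxy)phenyl]propan-1-one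
Product: 10 (1R,2R)-2-(4-allyl-2-bromo-6-methoxyphenoxy)-1-[3,5-dimethoxy-4-(triisopropylsilyloxy)phenyl]propan-1-ol
Conditions: K-Selectride, THF, −78 °C; aq. NH4Cl
Reagents that add atoms: none
Why: In this substrate-controlled Felkin–Anh (polar) reduction the bulky hydride should attack anti to the perpendicular C2–OAr bond and past the C2 hydrogen, which sets C1 as R (threo to C2), while the potassium counter-ion and the weakly Lewis-basic aryl ether oxygen disfavour the chelate pathway that would give the erythro epimer.

Step 7
Reactants: 10 (1R,2R)-2-(4-allyl-2-bromo-6-methoxyphenoxy)-1-[3,5-dimethoxy-4-(triisopropylsilyloxy)phenyl]propan-1-ol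
Product: 11 (2R,3R)-7-allyl-2-[3,5-dimethoxy-4-(triisopropylsilyloxy)phenyl]-5-methoxy-3-methyl-2,3-dihydro-1,4-benzodioxine
Conditions: Pd(OAc)2 (3 mol %), rac-2-(di-tert-butylphosphino)-1,1′-binaphthyl (4 mol %), Cs2CO3 (1.5 equiv), degassed toluene, 70 °C
Reagents that add atoms: none
Why: Ligated Pd(0) inserts into the C8a–Br bond, carbonate removes the C2–OH proton so that the alkoxide binds palladium, and C(sp2)–O reductive elimination from the resulting seven-membered aryl(alkoxo)palladacycle gives the O1–C8a bond. The closest known reaction type is the palladium-catalysed intramolecular etherification of ortho-haloaryl ethers bearing secondary alcohols (Buchwald–Hartwig C–O coupling), which gives 2-substituted 1,4-benzodioxanes from enantioenriched alcohols without loss of configuration. The one ring formed is the six-membered 1,4-dioxane, closed by reductive elimination at the ring A carbon ortho to the O4 tether, the palladacycle contracting from seven to six members. No stereocentre is created, and C2 and C3 are carried through unchanged because no bond at either carbon is made or broken. The selectivity required is C–O reductive elimination over β-hydride elimination of the secondary benzylic alkoxide (which would give a debrominated aryl ketone), and it is secured by the bulky, electron-rich di-tert-butyl binaphthyl phosphine and by the short ortho tether. The carbonate base and moderate temperature should keep the allyl group from isomerising to the propenyl arene and leave the aryl silyl ether intact.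

Step 8
Reactants: 11 (2R,3R)-7-allyl-2-[3,5-dimethoxy-4-(triisopropylsilyloxy)phenyl]-5-methoxy-3-methyl-2,3-dihydro-1,4-benzodioxine
Product: 12 4-[(2R,3R)-7-allyl-5-methoxy-3-methyl-2,3-dihydro-1,4-benzodioxin-2-yl]-2,6-dimethoxyphenol
Conditions: TBAF, AcOH, THF, 0 °C
Reagents that add atoms: none
Why: Fluoride-induced desilylation of the aryl silyl ether should be fast at 0 °C, and the acetic acid buffer keeps the liberated para-hydroxybenzyl ether protonated so that no quinone methide opening of the O1–C2 bond can epimerise C2.

**Compound list**

1 | eugenol (4-allyl-2-methoxyphenol) | C=CCc1ccc(O)c(OC)c1 | starting material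
2 | 4-allyl-2-bromo-6-methoxyphenol | C=CCc1cc(Br)c(O)c(OC)c1 | intermediate
3 | methyl (S)-lactate | C[C@H](O)C(=O)OC | starting material
4 | methyl (2R)-2-(4-allyl-2-bromo-6-methoxyphenoxy)propanoate | C=CCc1cc(OC)c(O[C@H](C)C(=O)OC)c(Br)c1 | intermediate
5 | (2R)-2-(4-allyl-2-bromo-6-methoxyphenoxy)-N-methoxy-N-methylpropanamide | C=CCc1cc(OC)c(O[C@H](C)C(=O)N(C)OC)c(Br)c1 | intermediate
6 | 4-bromo-2,6-dimethoxyphenol | COc1cc(Br)cc(OC)c1O | starting material
7 | (4-bromo-2,6-dimethoxyphenoxy)triisopropylsilane | COc1cc(Br)cc(OC)c1O[Si](C(C)C)(C(C)C)C(C)C | intermediate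
8 | [3,5-dimethoxy-4-(triisopropylsilyloxy)phenyl]magnesium bromide | COc1cc([Mg]Br)cc(OC)c1O[Si](C(C)C)(C(C)C)C(C)C | intermediate
9 | (2R)-2-(4-allyl-2-bromo-6-methoxyphenoxy)-1-[3,5-dimethoxy-4-(triisopropylsilyloxy)phenyl]propan-1-one | C=CCc1cc(OC)c(O[C@H](C)C(=O)c2cc(OC)c(O[Si](C(C)C)(C(C)C)C(C)C)c(OC)c2)c(Br)c1 | intermediate
10 | (1R,2R)-2-(4-allyl-2-bromo-6-methoxyphenoxy)-1-[3,5-dimethoxy-4-(triisopropylsilyloxy)phenyl]propan-1-ol | C=CCc1cc(OC)c(O[C@H](C)[C@H](O)c2cc(OC)c(O[Si](C(C)C)(C(C)C)C(C)C)c(OC)c2)c(Br)c1 | intermediate
11 | (2R,3R)-7-allyl-2-[3,5-dimethoxy-4-(triisopropylsilyloxy)phenyl]-5-methoxy-3-methyl-2,3-dihydro-1,4-benzodioxine | C=CCc1cc(OC)c2c(c1)O[C@H](c1cc(OC)c(O[Si](C(C)C)(C(C)C)C(C)C)c(OC)c1)[C@@H](C)O2 | intermediate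
12 | 4-[(2R,3R)-7-allyl-5-methoxy-3-methyl-2,3-dihydro-1,4-benzodioxin-2-yl]-2,6-dimethoxyphenol | C=CCc1cc(OC)c2c(c1)O[C@H](c1cc(OC)c(O)c(OC)c1)[C@@H](C)O2 | target

**Step count**

Total step count: 8. Longest linear sequence: 7 (steps 1, 2, 3, 5, 6, 7, 8 from eugenol); step 4 is a one-step branch.

**Steps most likely to fail**

Step 7. The risk is that β-hydride elimination from the palladium alkoxide outruns C–O reductive elimination, or that the arylpalladium species engages the allyl group (Heck-type insertion or isomerisation). The fallback closes the same ring at the other end of O1, by benzylic substitution instead of cross-coupling. It sets out from 10. The hydroxyl is deprotonated (NaH, THF), bromine–lithium exchange with t-BuLi at −78 °C is followed by trapping with B(OMe)3, which should give dimethyl [5-allyl-2-({(1R,2R)-1-[3,5-dimethoxy-4-(triisopropylsilyloxy)phenyl]-1-hydroxypropan-2-yl}oxy)-3-methoxyphenyl]boronate F1. This is oxidised in the same flask (H2O2, aq. NaHCO3) to the catechol monoether (1R,2R)-2-(4-allyl-2-hydroxy-6-methoxyphenoxy)-1-[3,5-dimethoxy-4-(triisopropylsilyloxy)phenyl]propan-1-ol F2. A catalytic amount of acid (Amberlyst-15, CH2Cl2, rt) should then ionise the electron-rich benzylic alcohol, and capture of the cation by the neighbouring phenol should favour the trans ring with both substituents equatorial. C3 is untouched, and the route is rejoined at 11.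

Step 6. The risk is poor facial selectivity if a chelated transition state competes with the Felkin–Anh one, which would give erythro material that is hard to separate. The fallback sets C1 by carbon–carbon bond formation instead of hydride delivery, so that chelation works for the threo isomer. It sets out from 4. DIBAL-H in CH2Cl2 at −78 °C should give (2R)-2-(4-allyl-2-bromo-6-methoxyphenoxy)propanal F3, which is used cold and without chromatography. Addition of Grignard reagent 8 in the presence of MgBr2·OEt2 (CH2Cl2, −78 °C) should proceed through the Cram chelate, with the aryl group entering anti to the methyl group, and the route is rejoined at 10.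

Step 1. The risk is competing addition of bromine to the allyl double bond, or over-bromination. The fallback masks the alkene during ring bromination. It sets out from 1. Excess Br2 (CHCl3, 0 °C) should brominate both the ring and the alkene to give 2-bromo-4-(2,3-dibromopropyl)-6-methoxyphenol F4 (its CHBr centre is racemic and irrelevant). Reductive debromination with zinc dust in AcOH/EtOH should regenerate the allyl group, and the route is rejoined at 2.

**Further compounds**

F1 | step 7 | dimethyl [5-allyl-2-({(1R,2R)-1-[3,5-dimethoxy-4-(triisopropylsilyloxy)phenyl]-1-hydroxypropan-2-yl}oxy)-3-methoxyphenyl]boronate | C=CCc1cc(OC)c(O[C@H](C)[C@H](O)c2cc(OC)c(O[Si](C(C)C)(C(C)C)C(C)C)c(OC)c2)c(B(OC)OC)c1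
F2 | step 7 | (1R,2R)-2-(4-allyl-2-hydroxy-6-methoxyphenoxy)-1-[3,5-dimethoxy-4-(triisopropylsilyloxy)phenyl]propan-1-ol | C=CCc1cc(OC)c(O[C@H](C)[C@H](O)c2cc(OC)c(O[Si](C(C)C)(C(C)C)C(C)C)c(OC)c2)c(O)c1
F3 | step 6 | (2R)-2-(4-allyl-2-bromo-6-methoxyphenoxy)propanal | C=CCc1cc(OC)c(O[C@H](C)C=O)c(Br)c1
F4 | step 1 | 2-bromo-4-(2,3-dibromopropyl)-6-methoxyphenol | COc1cc(CC(Br)CBr)cc(Br)c1O
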